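**Plan**

Locants: chroman O1, C2 (spiro, = C2′), C3, C4 (CHPh); carbocycle C1′(=CH)–C2′–C3′–C4′–C4a′–C5′(Me)–C6′–C7′–C8′(i-Pr)–C8a′; ring A = C4a′/C5′/C6′/C7′/C8′/C8a′, ring B = C1′/C2′/C3′/C4′/C4a′/C8a′.
Cuts: first C8′–C8a′ (ring A, with the C1′=C8a′ alkene read as a C1′/C8a′ epoxide); then O1–C2 and C3–C4 (ortho-quinone methide hetero-Diels–Alder on an exocyclic methylene of ring B); then C1′=C8a′ and C4′–C4a′ of ring B (aldol condensation and Michael addition).
Forward order: ring B from citronellal and methyl vinyl ketone, then its epoxide and methylene, then the chroman with the arene and phenyl group, and last ring A by an epoxide-initiated cation–olefin cyclization; dehydration of the C1′ carbinol restores C1′=C8a′.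
Enabling feature: C1′=C8a′ lies between the fully substituted spiro carbon C2′ and the ring-fusion carbon, so its epoxide can be attacked only at C8a′ and the C1′ alcohol left behind can eliminate only toward C8a′; the chain on C4a′ holds the inner carbon of its Me2C=CH group six atoms from C8a′.
Stereochemistry: C5′ from (R)-citronellal; C4a′ from the amine catalyst; epoxide anti to the chain; C2 and C4 in the cycloaddition (O1 anti to the epoxide); C8′ from the chair transition state of the ring closure.

Key step: step 6

Remark: 2,4,6-trihydroxybenzene-1,3-dicarbaldehyde is treated as a purchasable starting material; the two phenols not used in the cycloaddition are masked as acetates only for steps 6 to 8.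

**Step 1**
Reactants: 1 (R)-citronellal; 2 methyl vinyl ketone
Product: 4 (4R)-4-[(2R)-6-methylhept-5-en-2-yl]cyclohex-2-en-1-one, via keto aldehyde 3 (not isolated)
Conditions: (R)-2-[methoxy(diphenyl)methyl]pyrrolidine (5 mol%), ethyl 3,4-dihydroxybenzoate (20 mol%), neat, 4 °C; then LiOH, i-PrOH, rt
Reagents that add atoms: none
Why: Enamine-mediated Michael addition followed by base-induced intramolecular aldol condensation (a Robinson-type annulation) builds ring B; the diphenyl(methoxy)methyl group of the (R)-pyrrolidine shields one enamine face, so C4a′ is set by the catalyst independently of the citronellal stereocentre, which becomes C5′.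

**Step 2**
Reactants: 4 (4R)-4-[(2R)-6-methylhept-5-en-2-yl]cyclohex-2-en-1-one
Product: 5 (1R,5R,6R)-5-[(2R)-6-methylhept-5-en-2-yl]-7-oxabicyclo[4.1.0]heptan-2-one
Conditions: H2O2 (30% aq.), NaOH (cat.), MeOH, 0 °C
Reagents that add atoms: hydrogen peroxide, OO
Why: Weitz–Scheffer nucleophilic epoxidation touches only the electron-poor enone double bond and hydroperoxide should add anti to the pseudo-equatorial C4 side chain, so the oxirane forms trans to the chain while the trisubstituted side-chain alkene is left alone.

**Step 3**
Reactants: 5 (1R,5R,6R)-5-[(2R)-6-methylhept-5-en-2-yl]-7-oxabicyclo[4.1.0]heptan-2-one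
Product: 6 (1S,5R,6R)-2-methylidene-5-[(2R)-6-methylhept-5-en-2-yl]-7-oxabicyclo[4.1.0]heptane
Conditions: Ph3PCH3Br, KOt-Bu, THF, 0 °C → rt
Reagents that add atoms: methyltriphenylphosphonium bromide, C[P+](c1ccccc1)(c1ccccc1)c1ccccc1.[Br-]
Why: Wittig methylenation of the ketone gives the 1,1-disubstituted alkene needed as dienophile; α,β-epoxy ketones are methylenated without opening of the oxirane and no stereocentre is affected.

**Step 4**
Reactants: 6 (1S,5R,6R)-2-methylidene-5-[(2R)-6-methylhept-5-en-2-yl]-7-oxabicyclo[4.1.0]heptane; 7 benzaldehyde; 8 2,4,6-trihydroxybenzene-1,3-dicarbaldehyde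
Product: 10 epoxy spirochroman (2S,4S; ring A still open; oxirane anti to O1), via ortho-quinone methide 9 (not isolated)
Conditions: ethylenediammonium diacetate (20 mol%), MeCN, 60 °C
Reagents that add atoms: none
Why: Knoevenagel condensation of 7 with the free ring position of 8 gives ortho-quinone methide 9, which is trapped in an inverse-electron-demand hetero-Diels–Alder reaction by the unhindered 1,1-disubstituted methylene of 6 (the trisubstituted side-chain alkene would have to bond through an internal carbon and should be slower); O1 should add to C2 on the face anti to the adjacent epoxide C–O bond with the more branched epoxide arm exo, which places phenyl cis to C3′ and gives the (2S,4S) isomer, to be separated from minor diastereomers by chromatography.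

**Step 5**
Reactants: 10 epoxy spirochroman
Product: 11 epoxy spirochroman 5,7-diacetate
Conditions: Ac2O, pyridine, DMAP (cat.), CH2Cl2, 0 °C → rt
Reagents that add atoms: acetic anhydride, CC(=O)OC(C)=O
Why: Standard acylation masks the two acidic phenols, which would otherwise consume the aluminium Lewis acid of step 6 and the sulfamoylating reagent of step 8; no stereocentre is involved.

**Step 6**
Reactants: 11 epoxy spirochroman 5,7-diacetate
Product: 12 ring-A-closed C1′ alcohol with 8′-isopropenyl group (cis-fused; 5,7-diacetate)
Conditions: MeAlCl2 (3 equiv), CH2Cl2, −78 → −20 °C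
Reagents that add atoms: none
Why: MeAlCl2 binds the oxirane oxygen and the C8a′–O bond breaks with backside participation of the inner carbon of the Me2C=CH group, a Lewis-acid-promoted epoxide-initiated cation–olefin (epoxy-ene) cyclization, after which the 2-propyl cation loses a methyl proton to give the isopropenyl group. Ring A closes in the 6-exo mode with respect to the oxirane (the oxygen stays outside the new ring on C1′) and in the Markovnikov sense with respect to the alkene, which reacts through its less substituted carbon. C8a′ is set by inversion, that is by the configuration of the epoxide (anti to the chain), so the decalin is cis-fused and H-8a′ ends cis to the C1′ oxygen. C8′ is set in a chair transition state in which the C5′ methyl group and the developing cationic carbon are both equatorial, while the chain is equatorial on ring B and the new bond forms axially (trans-diaxial opening); this gives the 5′,8′-trans relationship of the target. The step needs opening at C8a′ and not at C1′, and π-participation and not a hydride shift: C1′ is neopentylic and β to the electron-withdrawing aryloxy oxygen on the quaternary spiro carbon, and only C8a′ is six atoms from the alkene carbon.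

**Step 7**
Reactants: 12 ring-A-closed C1′ alcohol with 8′-isopropenyl group
Product: 13 ring-A-closed C1′ alcohol with 8′-isopropyl group (5,7-diacetate)
Conditions: H2 (1 atm), RhCl(PPh3)3 (5 mol%), benzene/EtOH, rt
Reagents that add atoms: none
Why: Homogeneous hydrogenation with RhCl(PPh3)3 saturates the unhindered 1,1-disubstituted isopropenyl group, the only C=C bond present at this stage, and should leave the hindered aryl aldehydes, the acetates and all stereocentres untouched (the new isopropyl carbon is not stereogenic).

**Step 8**
Reactants: 13 ring-A-closed C1′ alcohol with 8′-isopropyl group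
Product: 14 Guajadial D 5,7-diacetate
Conditions: methyl N-(triethylammoniosulfonyl)carbamate (inner salt), benzene, 50–70 °C
Reagents that add atoms: none
Why: Burgess dehydration is a thermal syn-elimination of the derived sulfamate; C2′ carries no hydrogen and H-8a′ is cis to the C1′ oxygen (the ring bond entered anti to it in step 6), so only the C1′=C8a′ double bond can form, and the stereocentre at C8a′ is erased on purpose.

**Step 9**
Reactants: 14 Guajadial D 5,7-diacetate
Product: 15 Guajadial D
Conditions: K2CO3 (0.3 equiv), MeOH, 0 °C → rt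
Reagents that add atoms: none
Why: Mild base-catalysed methanolysis (transesterification) cleaves the two activated aryl acetates without touching the aldehydes, the tertiary allylic aryl ether or any stereocentre, and releases the target.

**Compound list**

1 | (R)-citronellal, (3R)-3,7-dimethyloct-6-enal | CC(C)=CCC[C@@H](C)CC=O | starting material
2 | methyl vinyl ketone, but-3-en-2-one | CC(=O)C=C | starting material
3 | (2R,3R)-3,7-dimethyl-2-(3-oxobutyl)oct-6-enal (not isolated) | CC(C)=CCC[C@@H](C)[C@H](C=O)CCC(C)=O | intermediate
4 | (4R)-4-[(2R)-6-methylhept-5-en-2-yl]cyclohex-2-en-1-one | CC(C)=CCC[C@@H](C)[C@H]1CCC(=O)C=C1 | intermediate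
5 | (1R,5R,6R)-5-[(2R)-6-methylhept-5-en-2-yl]-7-oxabicyclo[4.1.0]heptan-2-one (oxirane anti to the side chain) | CC(C)=CCC[C@@H](C)[C@H]1CCC(=O)[C@@H]2O[C@H]12 | intermediate
6 | (1S,5R,6R)-2-methylidene-5-[(2R)-6-methylhept-5-en-2-yl]-7-oxabicyclo[4.1.0]heptane | CC(C)=CCC[C@@H](C)[C@H]1CCC(=C)[C@@H]2O[C@H]12 | intermediate
7 | benzaldehyde | O=Cc1ccccc1 | starting material
8 | 2,4,6-trihydroxybenzene-1,3-dicarbaldehyde | O=Cc1c(O)cc(O)c(C=O)c1O | starting material
9 | ortho-quinone methide, 5-benzylidene-2,4-dihydroxy-6-oxocyclohexa-1,3-diene-1,3-dicarbaldehyde (not isolated) | O=C1C(=Cc2ccccc2)C(O)=C(C=O)C(O)=C1C=O | intermediate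
10 | epoxy spirochroman: (2S,4S)-5,7-dihydroxy-4-phenylchromane-6,8-dicarbaldehyde spiro-linked at C2 (= C2′) to ring B, which carries the 1′,8a′-epoxide (oxygen anti to O1) and on C4a′ the (2R)-6-methylhept-5-en-2-yl chain (syn to O1); ring A open | CC(C)=CCC[C@@H](C)[C@H]2CC[C@@]3([C@@H]4O[C@@H]42)C[C@@H](c1ccccc1)c1c(O)c(C=O)c(O)c(C=O)c1O3 | intermediate
11 | 5,7-di-O-acetate of 10 | CC(C)=CCC[C@@H](C)[C@H]2CC[C@@]3([C@@H]4O[C@@H]42)C[C@@H](c1ccccc1)c1c(OC(C)=O)c(C=O)c(OC(C)=O)c(C=O)c1O3 | intermediate
12 | ring-A-closed alcohol, 5,7-diacetate: cis-fused decalin, C1′–OH anti to O1 and cis to H-8a′, H-4a′ and H-8a′ cis, 8′-isopropenyl trans to 5′-methyl | CC(=C)[C@@H]1CC[C@@H](C)[C@H]2CC[C@@]3([C@H](O)[C@@H]12)C[C@@H](c1ccccc1)c1c(OC(C)=O)c(C=O)c(OC(C)=O)c(C=O)c1O3 | intermediate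
13 | 8′-isopropyl analogue of 12 (same configuration, 5,7-diacetate) | CC(C)[C@@H]1CC[C@@H](C)[C@H]2CC[C@@]3([C@H](O)[C@@H]12)C[C@@H](c1ccccc1)c1c(OC(C)=O)c(C=O)c(OC(C)=O)c(C=O)c1O3 | intermediate
14 | Guajadial D 5,7-diacetate | CC(C)[C@@H]1CC[C@@H](C)[C@H]2CC[C@@]3(C=C12)C[C@@H](c1ccccc1)c1c(OC(C)=O)c(C=O)c(OC(C)=O)c(C=O)c1O3 | intermediate
15 | Guajadial D | CC(C)[C@@H]1CC[C@@H](C)[C@H]2CC[C@@]3(C=C12)C[C@@H](c1ccccc1)c1c(O)c(C=O)c(O)c(C=O)c1O3 | target

**Step count and risks**

Total step count: 9. Longest linear sequence: 9 steps (1 to 15).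

Steps most likely to fail:

Step 4. The quinone methide may add to the trisubstituted side-chain alkene of 6 instead of the ring methylene, the vinyl epoxide may be opened by the acidic phenol before the cycloaddition, and the facial selectivity may be modest. Fallback: the side chain is carried as a monosubstituted vinyl group, which is inert toward the quinone methide, and the isopropylidene terminus is restored after the cycloaddition. Setting out from 4, ethenolysis (ethylene, second-generation Grubbs catalyst, CH2Cl2) should give (4R)-4-[(2R)-hex-5-en-2-yl]cyclohex-2-en-1-one F1. Epoxidation as in step 2 should give (1R,5R,6R)-5-[(2R)-hex-5-en-2-yl]-7-oxabicyclo[4.1.0]heptan-2-one F2, and methylenation as in step 3 should give (1S,5R,6R)-5-[(2R)-hex-5-en-2-yl]-2-methylidene-7-oxabicyclo[4.1.0]heptane F3. The three-component cycloaddition with 7 and 8 should then give the hex-5-en-2-yl analogue of 10 F4. Cross-metathesis of F4 with 2-methylbut-2-ene (second-generation Grubbs catalyst) comes back to the route at 10.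

Step 6. The activated epoxide may ionise without participation of the alkene (hydride shift to a ketone, capture of chloride), or the tertiary cation may lose the ring proton and so destroy the C8′ stereocentre.

Step 8. The carbinol is neopentylic and flanked by a quaternary and a tertiary carbon, so sulfamate formation may be slow and ionisation with a 1,2-shift from C2′ may compete with the syn-elimination. Fallback through the ketone: setting out from 13, Dess–Martin oxidation should give the C1′ ketone F5. KHMDS/PhNTf2 (THF, −78 °C) can enolise it only toward C8a′ and should give the enol triflate F6. Reduction with Pd(OAc)2, PPh3, Bu3N and HCO2H (DMF, 60 °C; zerovalent palladium formed in the flask) replaces the triflate by hydrogen and comes back to the route at 14.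

**Further compounds**

F1 | step 4 | (4R)-4-[(2R)-hex-5-en-2-yl]cyclohex-2-en-1-one | C=CCC[C@@H](C)[C@H]1CCC(=O)C=C1
F2 | step 4 | (1R,5R,6R)-5-[(2R)-hex-5-en-2-yl]-7-oxabicyclo[4.1.0]heptan-2-one | C=CCC[C@@H](C)[C@H]1CCC(=O)[C@@H]2O[C@H]12
F3 | step 4 | (1S,5R,6R)-5-[(2R)-hex-5-en-2-yl]-2-methylidene-7-oxabicyclo[4.1.0]heptane | C=CCC[C@@H](C)[C@H]1CCC(=C)[C@@H]2O[C@H]12
F4 | step 4 | hex-5-en-2-yl analogue of epoxy spirochroman 10 | C=CCC[C@@H](C)[C@H]2CC[C@@]3([C@@H]4O[C@@H]42)C[C@@H](c1ccccc1)c1c(O)c(C=O)c(O)c(C=O)c1O3
F5 | step 8 | C1′ ketone from 13 | CC(C)[C@@H]1CC[C@@H](C)[C@H]2CC[C@@]3(C(=O)[C@@H]12)C[C@@H](c1ccccc1)c1c(OC(C)=O)c(C=O)c(OC(C)=O)c(C=O)c1O3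
F6 | step 8 | C1′ enol triflate (C1′=C8a′) | CC(C)[C@@H]1CC[C@@H](C)[C@H]2CC[C@@]3(C(OS(=O)(=O)C(F)(F)F)=C12)C[C@@H](c1ccccc1)c1c(OC(C)=O)c(C=O)c(OC(C)=O)c(C=O)c1O3
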